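**Retrosynthetic overview** (chain carbons numbered C1 = ArCH2 to C16)
1. Last step: one reductive double desulfonylation unmasks both β,γ-unsaturated ketones from a bis(β-keto sulfone).
2. C4–C5 and C12–C13 come from C-acylation of two lithiated allyl sulfones (the aryl-bearing E-allyl sulfone and prenyl phenyl sulfone) by a C11 core carrying a free enoic acid (C5) and a methyl ester (C12).
3. Core: the key C7–C8 bond is made by Ni-electrocatalytic decarboxylative alkenylation with (E)-3-iodobut-2-enoic acid (sets 6E); C9–C10 by a visible-light Giese addition to acrylic acid; C11 (S) is bought as (S)-Roche ester.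
4. Aryl–C1 bond: photo-Claisen rearrangement of the ether made from 4-methoxy-2-methylphenol and the isoprene/PhSO2Cl 1,4-adduct (sets 2E).
5. No ring is formed; the only ring, the benzene ring, is bought.

Assumption: C11 is read as S from the SMILES, and (E)-3-iodobut-2-enoic acid and prenyl phenyl sulfone are taken as catalogue compounds.

**Step 1**
Reactants: 1 isoprene; 2 benzenesulfonyl chloride
Product: 3 (E)-4-chloro-2-methylbut-2-en-1-yl phenyl sulfone
Conditions: CuCl (2 mol %), Et3N·HCl (2 mol %), MeCN, 100 °C, sealed tube; recrystallise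
Reagents that add atoms: none
Why: Copper-catalysed atom-transfer radical addition (Kharasch-type chlorosulfonylation): PhSO2• adds reversibly at the CH2 next to the methyl-bearing carbon and CuCl2 returns chlorine to the unhindered allyl terminus, giving the crystalline E 1,4-adduct.

**Step 2**
Reactants: 4 4-methoxy-2-methylphenol; 3 (E)-4-chloro-2-methylbut-2-en-1-yl phenyl sulfone
Product: 5 4-methoxy-2-methylphenyl (E)-3-methyl-4-(phenylsulfonyl)but-2-en-1-yl ether
Conditions: K2CO3, acetone, 50 °C
Reagents that add atoms: none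
Why: Williamson O-allylation (SN2 at the primary allylic chloride; should base first cause 1,4-elimination to the sulfonyl diene, oxa-1,6-addition of the phenoxide leads to the same E ether).

**Step 3**
Reactants: 5 4-methoxy-2-methylphenyl (E)-3-methyl-4-(phenylsulfonyl)but-2-en-1-yl ether
Product: 6 4-methoxy-2-methyl-6-[(E)-3-methyl-4-(phenylsulfonyl)but-2-en-1-yl]phenol
Conditions: hν (300 nm), degassed MeOH, rt, stopped at about 70 % conversion
Reagents that add atoms: none
Why: Photo-Claisen rearrangement: excitation of the aryl ether homolyses the O–allyl bond and the caged phenoxyl/allyl radical pair recombines through the primary allyl carbon at the only open ortho position (para and the other ortho position are substituted) with the E olefin kept, then tautomerises to the phenol.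

**Step 4**
Reactants: 7 methyl (S)-3-hydroxy-2-methylpropanoate (Roche ester)
Product: 8 methyl (R)-3-iodo-2-methylpropanoate
Conditions: I2, PPh3, imidazole, CH2Cl2, 0 °C → rt
Reagents that add atoms: iodine, [I][I]
Why: Appel iodination of the primary alcohol; no bond to the stereocentre is touched (the R descriptor only reflects the higher priority of CH2I).

**Step 5**
Reactants: 8 methyl (R)-3-iodo-2-methylpropanoate; 9 acrylic acid
Product: 10 (5S)-6-methoxy-5-methyl-6-oxohexanoic acid
Conditions: (Me3Si)3SiH (1.3 equiv), 4CzIPN (2,4,5,6-tetrakis(carbazol-9-yl)isophthalonitrile, 2 mol %), MeCN, 450 nm LEDs, rt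
Reagents that add atoms: none
Why: Visible-light-initiated Giese reaction: silyl-radical iodine abstraction gives the primary radical, which adds to acrylic acid and is capped by hydrogen transfer from the silane; the neighbouring stereocentre never becomes a radical or an enolate.

**Step 6**
Reactants: 10 (5S)-6-methoxy-5-methyl-6-oxohexanoic acid; 11 N-hydroxyphthalimide; 12 (2E)-3-iodobut-2-enoic acid
Product: 14 (2E,7S)-8-methoxy-3,7-dimethyl-8-oxooct-2-enoic acid, via redox-active ester 13 (not isolated)
Conditions: 11, N,N'-diisopropylcarbodiimide, DMAP (cat.), CH2Cl2, rt; evaporate; then 12 (1.5 equiv), NiCl2·6H2O (10 mol %), 2,2'-bipyridine (10 mol %), AgNO3 (0.3 equiv), LiCl, DMF, Mg anode / reticulated vitreous carbon cathode, constant current, rt; 1 M HCl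
Reagents that add atoms: none
Why: Proposed new method: Ni-electrocatalytic decarboxylative alkenylation in which the alkenyl partner is an unprotected, conjugated β-iodo-enoic acid (a vinylogous acyl iodide) — cathodically formed low-valent nickel/bipyridine inserts into the C–I bond with retention while the carboxyl group sits as its magnesium salt from the anode, the primary radical released from 13 at the silver-nanoparticle-coated cathode is captured at nickel, and reductive elimination gives the E trisubstituted enoic acid (radical conjugate attack on 12 is slow because its β-carbon is fully substituted); closest known reaction type: Ni-electrocatalytic decarboxylative alkenylation of redox-active esters with unactivated alkenyl iodides on silver-modified cathodes, and Pd-catalysed Negishi coupling of free 3-iodobut-2-enoic acids.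

**Step 7**
Reactants: 14 (2E,7S)-8-methoxy-3,7-dimethyl-8-oxooct-2-enoic acid; 15 1,1'-carbonyldiimidazole; 6 4-methoxy-2-methyl-6-[(E)-3-methyl-4-(phenylsulfonyl)but-2-en-1-yl]phenol
Product: 18 methyl (2S,6E,10E)-12-(2-hydroxy-5-methoxy-3-methylphenyl)-2,6,10-trimethyl-8-oxo-9-(phenylsulfonyl)dodeca-6,10-dienoate, via acyl imidazole 16 (not isolated), via dilithio sulfone 17 (not isolated)
Conditions: 14, 15 (1.1 equiv), THF, rt; cannulate into 17 [6 (3.2 equiv), n-BuLi (6.4 equiv), THF, −78 °C]; −78 °C, 2 h; aq. NH4Cl (excess 6 recovered)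
Reagents that add atoms: none
Why: Julia-type C-acylation of an α-sulfonyl allyl carbanion: the lithiated sulfone attacks the acyl imidazole at its α-carbon far faster than the hindered methyl ester, both E olefins are kept, the product is shielded as its enolate, and the new sulfonyl-bearing centre (epimer mixture) is erased in step 9.

**Step 8**
Reactants: 18 methyl (2S,6E,10E)-12-(2-hydroxy-5-methoxy-3-methylphenyl)-2,6,10-trimethyl-8-oxo-9-(phenylsulfonyl)dodeca-6,10-dienoate; 19 prenyl phenyl sulfone
Product: 21 (2E,6E,11S)-1-(2-hydroxy-5-methoxy-3-methylphenyl)-3,7,11,15-tetramethyl-4,13-bis(phenylsulfonyl)hexadeca-2,6,14-triene-5,12-dione, via lithio sulfone 20 (not isolated)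
Conditions: 19 (5 equiv), n-BuLi (5 equiv), THF, −78 °C; add 18; −78 → −10 °C; aq. NH4Cl
Reagents that add atoms: none
Why: Acylation of lithiated prenyl sulfone (α-attack) by the methyl ester: the sulfonyl carbanion (pKa about 23) cannot remove the ester α-hydrogen at C11 (pKa about 30), and the phenol and the first keto sulfone are protected as lithium salts, so the stereocentre and the dienone survive; the second sulfonyl-bearing centre is again an irrelevant epimer mixture.

**Step 9**
Reactants: 21 (2E,6E,11S)-1-(2-hydroxy-5-methoxy-3-methylphenyl)-3,7,11,15-tetramethyl-4,13-bis(phenylsulfonyl)hexadeca-2,6,14-triene-5,12-dione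
Product: 22 (2E,6E,11S)-1-(2-hydroxy-5-methoxy-3-methylphenyl)-3,7,11,15-tetramethylhexadeca-2,6,14-triene-5,12-dione
Conditions: SmI2 (4.2 equiv, added until the blue colour persists), THF, −78 °C; then AcOH, −78 °C → rt
Reagents that add atoms: none
Why: Reductive desulfonylation of both β-keto sulfones (SmI2 electron transfer, C–S cleavage to samarium dienolates) followed by kinetic α-protonation, which keeps both β,γ-olefins out of conjugation, leaves the 2E and 6E olefins untouched and never enolises towards C11.

**Compound list**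
1 | isoprene (2-methylbuta-1,3-diene) | C=CC(C)=C | starting material
2 | benzenesulfonyl chloride | O=S(=O)(Cl)c1ccccc1 | starting material
3 | (E)-4-chloro-2-methylbut-2-en-1-yl phenyl sulfone | ClC/C=C(\C)CS(=O)(=O)c1ccccc1 | intermediate
4 | 4-methoxy-2-methylphenol | COc1ccc(O)c(C)c1 | starting material
5 | 4-methoxy-2-methylphenyl (E)-3-methyl-4-(phenylsulfonyl)but-2-en-1-yl ether | COc1ccc(OC/C=C(\C)CS(=O)(=O)c2ccccc2)c(C)c1 | intermediate
6 | 4-methoxy-2-methyl-6-[(E)-3-methyl-4-(phenylsulfonyl)but-2-en-1-yl]phenol | COc1cc(C)c(O)c(C/C=C(\C)CS(=O)(=O)c2ccccc2)c1 | intermediate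
7 | methyl (S)-3-hydroxy-2-methylpropanoate (Roche ester) | OC[C@H](C)C(=O)OC | starting material
8 | methyl (R)-3-iodo-2-methylpropanoate | IC[C@H](C)C(=O)OC | intermediate
9 | acrylic acid | C=CC(=O)O | starting material
10 | (5S)-6-methoxy-5-methyl-6-oxohexanoic acid | OC(=O)CCC[C@H](C)C(=O)OC | intermediate
11 | N-hydroxyphthalimide | ON1C(=O)c2ccccc2C1=O | starting material
12 | (2E)-3-iodobut-2-enoic acid | OC(=O)/C=C(\C)I | starting material
13 | 6-(1,3-dioxoisoindolin-2-yl) 1-methyl (2S)-2-methylhexanedioate (redox-active ester) | O=C(CCC[C@H](C)C(=O)OC)ON1C(=O)c2ccccc2C1=O | intermediate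
14 | (2E,7S)-8-methoxy-3,7-dimethyl-8-oxooct-2-enoic acid | OC(=O)/C=C(\C)CCC[C@H](C)C(=O)OC | intermediate
15 | 1,1'-carbonyldiimidazole | O=C(n1ccnc1)n1ccnc1 | starting material
16 | methyl (2S,6E)-8-(imidazol-1-yl)-2,6-dimethyl-8-oxooct-6-enoate (acyl imidazole) | O=C(/C=C(\C)CCC[C@H](C)C(=O)OC)n1ccnc1 | intermediate
17 | lithium 2-[(2E)-4-lithio-3-methyl-4-(phenylsulfonyl)but-2-en-1-yl]-4-methoxy-6-methylphenolate (dilithio sulfone) | COc1cc(C)c(O[Li])c(C/C=C(\C)C([Li])S(=O)(=O)c2ccccc2)c1 | intermediate
18 | methyl (2S,6E,10E)-12-(2-hydroxy-5-methoxy-3-methylphenyl)-2,6,10-trimethyl-8-oxo-9-(phenylsulfonyl)dodeca-6,10-dienoate (epimers at C9) | COc1cc(C)c(O)c(C/C=C(\C)C(C(=O)/C=C(\C)CCC[C@H](C)C(=O)OC)S(=O)(=O)c2ccccc2)c1 | intermediate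
19 | prenyl phenyl sulfone (3-methylbut-2-en-1-yl phenyl sulfone) | CC(C)=CCS(=O)(=O)c1ccccc1 | starting material
20 | [3-methyl-1-(phenylsulfonyl)but-2-en-1-yl]lithium (lithio sulfone) | [Li]C(C=C(C)C)S(=O)(=O)c1ccccc1 | intermediate
21 | (2E,6E,11S)-1-(2-hydroxy-5-methoxy-3-methylphenyl)-3,7,11,15-tetramethyl-4,13-bis(phenylsulfonyl)hexadeca-2,6,14-triene-5,12-dione (epimers at C4 and C13) | COc1cc(C)c(O)c(C/C=C(\C)C(C(=O)/C=C(\C)CCC[C@H](C)C(=O)C(C=C(C)C)S(=O)(=O)c2ccccc2)S(=O)(=O)c2ccccc2)c1 | intermediate
22 | (2E,6E,11S)-1-(2-hydroxy-5-methoxy-3-methylphenyl)-3,7,11,15-tetramethylhexadeca-2,6,14-triene-5,12-dione | COc1cc(C)c(O)c(C/C=C(\C)CC(=O)/C=C(\C)CCC[C@H](C)C(=O)CC=C(C)C)c1 | target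

**Totals and risks**
Total: 9 steps. Longest linear sequence: 6 steps (7 → 8 → 10 → 14 → 18 → 21 → 22; the arene branch 1 + 2 → 3 → 5 → 6 → 18 → 21 → 22 is equally long).

Most likely to fail, first: step 6, the proposed new electrochemical coupling. Iodo acid 12 may be reduced directly at the cathode, its acidic proton costs charge, and radical addition–elimination could erode the E geometry. The fallback uses known chemistry, sets out from 8 and comes back at 14. Zinc insertion (Zn dust, cat. I2, DMF) gives (R)-(3-methoxy-2-methyl-3-oxopropyl)zinc iodide F4. Negishi coupling with vinyl bromide (Pd(PPh3)4) gives methyl (S)-2-methylpent-4-enoate F5. Hydroboration with 9-BBN gives methyl (S)-5-(9-borabicyclo[3.3.1]nonan-9-yl)-2-methylpentanoate F6. B-alkyl Suzuki–Miyaura coupling of F6 with 12 (PdCl2(dppf), AsPh3, Cs2CO3, DMF/H2O, rt) returns 14 with the E geometry retained.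

Second: step 3, the photo-Claisen rearrangement. Yields are typically moderate because of cage escape back to 4, recombination at the substituted ring positions and secondary photocyclisation of 6. The fallback sets out from 4 (with 3) and comes back at 6. Protection with MOMCl/i-Pr2NEt gives 4-methoxy-1-(methoxymethoxy)-2-methylbenzene F1. Ortho-lithiation (n-BuLi, TMEDA, Et2O) and transmetalation with ZnCl2 give [5-methoxy-2-(methoxymethoxy)-3-methylphenyl]zinc chloride F2, which is too weakly basic to eliminate HCl from 3. Negishi allylation of 3 (Pd(PPh3)4, THF) at the unsubstituted allyl terminus gives 5-methoxy-2-(methoxymethoxy)-1-methyl-3-[(2E)-3-methyl-4-(phenylsulfonyl)but-2-en-1-yl]benzene F3 with the E olefin kept. HCl in MeOH removes the MOM group and returns 6.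

Third: step 7, the fragment union. The enoyl imidazole 16 could lose its γ-proton to the carbanion (vinylketene) or acylate the phenoxide instead of carbon. The fallback changes both the order and the acyl donor; it sets out from 14 and comes back at 21. Lithio sulfone 20 (3.3 equiv) is acylated by the methyl ester of 14, with the carboxylate as spectator, to give (2E,7S)-3,7,11-trimethyl-8-oxo-9-(phenylsulfonyl)dodeca-2,10-dienoic acid F7. Treatment with 15 and then MeNHOMe·HCl gives the Weinreb amide (2E,7S)-N-methoxy-N,3,7,11-tetramethyl-8-oxo-9-(phenylsulfonyl)dodeca-2,10-dienamide F8. Addition of dilithio sulfone 17 forms a chelated tetrahedral adduct that can neither eliminate nor over-add, and work-up gives 21 directly; step 9 follows unchanged.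

**Further compounds**
F1 | step 3 | 4-methoxy-1-(methoxymethoxy)-2-methylbenzene | COCOc1ccc(OC)cc1C
F2 | step 3 | [5-methoxy-2-(methoxymethoxy)-3-methylphenyl]zinc chloride | COCOc1c(C)cc(OC)cc1[Zn]Cl
F3 | step 3 | 5-methoxy-2-(methoxymethoxy)-1-methyl-3-[(2E)-3-methyl-4-(phenylsulfonyl)but-2-en-1-yl]benzene | COCOc1c(C)cc(OC)cc1C/C=C(\C)CS(=O)(=O)c1ccccc1
F4 | step 6 | (R)-(3-methoxy-2-methyl-3-oxopropyl)zinc iodide | I[Zn]C[C@H](C)C(=O)OC
F5 | step 6 | methyl (S)-2-methylpent-4-enoate | C=CC[C@H](C)C(=O)OC
F6 | step 6 | methyl (S)-5-(9-borabicyclo[3.3.1]nonan-9-yl)-2-methylpentanoate | B1(CCC[C@H](C)C(=O)OC)C2CCCC1CCC2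
F7 | step 7 | (2E,7S)-3,7,11-trimethyl-8-oxo-9-(phenylsulfonyl)dodeca-2,10-dienoic acid | OC(=O)/C=C(\C)CCC[C@H](C)C(=O)C(C=C(C)C)S(=O)(=O)c1ccccc1
F8 | step 7 | (2E,7S)-N-methoxy-N,3,7,11-tetramethyl-8-oxo-9-(phenylsulfonyl)dodeca-2,10-dienamide | CON(C)C(=O)/C=C(\C)CCC[C@H](C)C(=O)C(C=C(C)C)S(=O)(=O)c1ccccc1
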